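Decide, before Tuesday's flask is charged, whether it gets more catalyst or stays at Monday's charge.

| flask | starting material | catalyst | target | time |
|---|---|---|---|---|
| Monday's | 0.500 M | 0.00100 M |  |  |
| Thursday's | 0.300 M | 0.00100 M |  |  |
| Wednesday's | 0.500 M | 0.00100 M | 0.250 M |  |
| Saturday's | 0.500 M | 0.00300 M |  |  |
| Tuesday's | 0.500 M | 0.00100 M |  | 29 min |

| run | time / min | [target] / M |
|---|---|---|
| Monday's run | 0.39 | 0.012 |
| Monday's run | 0.88 | 0.021 |
| Monday's run | 2.0 | 0.053 |
| Monday's run | 4.4 | 0.089 |
| Monday's run | 9.8 | 0.124 |
| Thursday's run | 0.39 | 0.003 |
| Thursday's run | 0.88 | 0.008 |
| Thursday's run | 2.0 | 0.030 |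
| Thursday's run | 4.4 | 0.050 |
| Thursday's run | 9.8 | 0.073 |
| Wednesday's run | 0.39 | 0.253 |
| Wednesday's run | 0.88 | 0.254 |
| Wednesday's run | 2.0 | 0.252 |
| Wednesday's run | 4.4 | 0.248 |
| Wednesday's run | 9.8 | 0.224 |
| Saturday's run | 0.39 | 0.024 |
| Saturday's run | 0.88 | 0.047 |
| Saturday's run | 2.0 | 0.099 |
| Saturday's run | 4.4 | 0.164 |
| Saturday's run | 9.8 | 0.193 |

(scatter of a reading: 0.003 M)

1. order of the initial rate in [starting material], near the charge of the Monday's run, the rate being that where two percent of its starting material are target (one fixed amount of target, the same in the runs compared)
2. order of the initial rate in [catalyst], near the charge of the Monday's run, the rate being that where two percent of its starting material are target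
3. target in the Tuesday's run at 29 min, as a share of the starting material charged

- Overall: starting material -> target, with catalyst as catalyst.
- Constant volume, constant temperature.
- An order is taken over about fifteen percent of the charge, up and down.

I compare Monday's and Saturday's flasks over nearly the same amount made. Monday's flask reads 0.053 M of target at 2.0 min, a mean rate of 0.0265 M min⁻¹, and Saturday's reads 0.047 M at 0.88 min, a mean rate of 0.0534 M min⁻¹, so a catalyst ratio n of 3.00 gives a rate ratio ρ, as read, of 2.02. Suppose the rate is a term proportional to catalyst plus a term free of it, an uncatalysed background. I then define φ, the catalysed share of Monday's rate, as the excess of ρ over one divided by the excess of n over one, which reads 0.508, give or take 0.0860 from the scatter. For a sum of this form, the local order in catalyst equals φ, so I commit to an order near 0.508.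

More catalyst therefore acts on about half of Monday's rate, and I leave Tuesday's flask at Monday's charge. Its reading at 29 min then lies beyond Monday's last reading at 9.8 min, and I expect some loss of target in Tuesday's flask, since Wednesday's run, charged with target, reads 0.252 M at 2.0 min and 0.224 M at 9.8 min.

The forecast gives an order of 1.3 in starting material, an order of 0.75 in catalyst, and target in Tuesday's flask at 29 min of 20 % of the starting material charged. Its order in catalyst differs from mine, and its ground for that order is that “Saturday's early rate is only about 2.2 times Monday's”.

The simulation gives an order of 1.1 in starting material, an order of 0.57 in catalyst, and target in Tuesday's flask at 29 min of 16.6 % of the starting material charged.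

    catalyst + starting material → target + catalyst (31.92 M⁻¹ min⁻¹)
    starting material → target (0.02616 min⁻¹)
    target → decomposed product (0.1074 min⁻¹)

The order in catalyst near Monday's charge, 0.57, stands below the order of the same flask without the uncatalysed step, because starting material also turns into target with no catalyst. In that second run, with the uncatalysed step taken away, φ, which I read as 0.508 for Monday's flask, is one by its definition, and the order in catalyst is 1.1.

(The earlier runs and the new flask are calculated from invented constants, noise included.)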